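## The problem

- **Ring system.** The target is a 2,3-dimethylchroman-4-one (ring B: O1, C2, C3, C4) fused to a benzene ring (ring A: C4a, C5, C6, C7, C8, C8a) in which every carbon is substituted. Ring A is a phloroglucinol with three different oxygens (ring ether O1, free 5-OH hydrogen-bonded to C4=O, 7-OMe) and three different carbon groups (the acyl carbon C4 at C4a, the hexanoic acid chain C1′–C6′ bound through C3′ to C6, a prenyl group at C8).
- **Regiochemistry.** The obvious arene precursors are symmetric, so each of the six substituents has to be placed by an argument and not by statistics.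
- **Stereocentres.** C2 (S) and C3 (S) are trans on ring B; C3′ (R) is benzylic. C2 can control C3, because the trans isomer is both the product of enolate methylation anti to the C2 methyl group and the more stable isomer. C3′ lies across ring A, six bonds from C2, and cannot be relayed from it, so a second, independent source of chirality is needed.
- **The hard bond.** C6–C3′ joins a secondary stereogenic carbon to an arene carbon flanked by two oxygen-bearing carbons, the worst case for intermolecular aryl-metal conjugate addition or Friedel–Crafts alkylation.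
- **Fragile groups.** C3 epimerises by enolisation and C2 by retro-oxa-Michael opening under base; the prenyl group is acid-labile and must survive any hydrogenation; the hydroxy acid can lactonise onto O5.
- **Enabling feature.** The free O5–H is ortho to C6, and the propyl arm C4′–C5′–C6′ on C3′ can be read as a saturated (E)-propenyl group. O5–C5–C6–C3′–C4′=C5′ is then the retron of an aromatic Claisen rearrangement: C5′, a methyl carbinol carbon bound to O5, hands its configuration to C3′, and C6 is the only ring-A carbon able to accept the allyl group.

## Retrosynthesis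

**20 ⇒ 18 ⇒ 17 (C1′ ester, C4′=C5′).** The acid 20 is traced to its methyl ester 18 and then to the (E)-hex-4-enoate 17. No skeletal bond is cut; the propyl arm becomes a propenyl group and this exposes the Claisen retron. The forward steps must hydrolyse an ester without base-induced epimerisation of ring B, and saturate a 1,2-disubstituted alkene beside the trisubstituted prenyl alkene.

**17 ⇒ 15 (cut C6–C3′, reconnect O5–C5′).** The hindered, stereogenic aryl–alkyl bond is exchanged for an aryl allyl ether, the 5-O-[(R,E)-hex-3-enoate-5-yl] ether 15.
- Against the neighbouring cuts: an intermolecular C6–C3′ disconnection (aryl metal plus hexenoate) or a C3′–C4′ disconnection (benzylic alkylation) leaves both the steric problem and an unrelated enantiocontrol problem.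
- The [3,3] shift delivers carbon intramolecularly, copies the configuration of C5′ onto C3′, and frees the 5-OH that the target needs.
- 15 is simpler than 17: it has no benzylic stereocentre, ring A is still pentasubstituted, and it is made by one C–O bond.
- Asked of the forward reaction: migration to C6 only, and a concerted suprafacial course.

**15 ⇒ 11 + 14 (cut O5–C5′); 14 ⇒ 12 + 13 (cut C3′=C4′).** The ether is made by Mitsunobu inversion from the 5-hydroxychromanone 11 and methyl (S,E)-5-hydroxyhex-3-enoate 14. The alcohol 14 comes in one step by cross-metathesis of purchased (S)-but-3-en-2-ol 12 with methyl but-3-enoate 13. An ether bond at a chelated phenol is far easier than any C–C bond at C6; the forward reaction must invert cleanly (SN2, not SN2′) and keep the E geometry.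

**11 ⇒ 9 ⇒ 7 (O5–CH3, then C3–CH3).** The free 5-OH is traced to the 5,7-dimethoxy compound 9, because the peri carbonyl lets a Lewis acid distinguish O5 from O7 by chelation. The C3 methyl group is removed to give the (S)-2-methylchromanone 7, since C2 can direct its introduction. Both are one-step changes that avoid any protecting group.

**7 ⇒ 5 (cut C4–C4a).** Ring B is opened at the acyl–arene bond to give the (S)-3-aryloxybutanoic acid 5. This cut is preferred over O1–C2 (oxa-Michael closure), which is reversible and would put C2 at risk. The forward Friedel–Crafts closure has one ortho position available, because the other carries the prenyl group.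

**5 ⇒ 3 + 4 (cut O1–C2).** The aryl ether is made by SN2 opening of purchased (R)-4-methyloxetan-2-one 4 by the phenoxide of 3, with inversion. The whole C2–C3–C4 unit and the C2 configuration arrive in one step from the chiral pool.

**3 ⇒ 1 + 2 (cut C8–C1″).** The prenyl phenol 3 comes from 3,5-dimethoxyphenol 1 and prenyl bromide 2. The two ortho positions of 1 are equivalent, so one ortho-C-prenyl product is possible. Placing the prenyl group first fixes the direction of the later ring closure and blocks the position para to O5 for the key step.

## Roads not taken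

**Alternative 1: coumarin first (the obvious route).**
- Cut: C6–C3′ and O5–C1′ together.
- Forward: Pechmann condensation of phloroglucinol with ethyl 3-oxohexanoate gives 5,7-dihydroxy-4-propylcoumarin A1. Acylation with tigloyl chloride gives the 8-tigloyl coumarin A2, ring B is closed by oxa-Michael addition, and methylation, prenylation, enantioselective conjugate reduction of the coumarin double bond and lactone hydrolysis follow.
- Why the chosen plan is better: A1 has two free ring positions and two free hydroxyls that differ only weakly, so acylation and later prenylation give regioisomers. Closure of A2 is a reversible oxa-Michael addition, racemic at C2 unless a second chiral catalyst is used, and its reversibility threatens C2 afterwards. C3′ must then be set by hydride delivery to a hindered coumarin beside a ketone. That makes two catalyst-controlled events of uncertain sense, against two stereospecific inversions of purchased alcohols in the chosen plan. The strongly acidic Pechmann and acylation steps also forbid an early prenyl group.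

**Alternative 2: one double reduction of a flat tricycle.**
- Cut: no skeletal bond; all three stereocentres are removed to give the achiral chromone–coumarin A3.
- Forward: a double enantioselective conjugate reduction (copper hydride or hydrogenation) of the coumarin C2′=C3′ and chromone C2=C3 bonds with one chiral ligand.
- Why the chosen plan is better: it is attractive on paper, but one ligand would have to choose the correct face at two electronically different β-carbons (an aryl-substituted enoate carbon and an oxygen-substituted enone carbon), and there is no basis to predict that the two senses match the required (3′R,2S) pair. The tetrasubstituted chromone double bond resists conjugate reduction, the product ketone can be over-reduced, and C3 is set by an uncontrolled protonation. The step cannot be defended; the Claisen transfer can.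

**Alternative 3: strain-release alkylation with a β-lactone.**
- Cut: C6–C3′, intermolecular.
- Forward: C6 of phenol 11 (or an aryl cuprate) opens (S)-4-propyloxetan-2-one A4 at its alkyl C–O bond with inversion, giving 20 directly.
- Why the chosen plan is better: a ring carbon flanked by OH and OMe would have to attack a secondary centre in SN2 fashion. O-acylation, O-alkylation and elimination to hex-2-enoic acid followed by non-stereospecific hydroarylation are all easier. The Lewis acid needed endangers the prenyl group, and the cuprate variant is incompatible with the C4 ketone. The Claisen route forms the same bond intramolecularly from an ether that is easy to make.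

Key step: step 8

Assumption: sodium and lithium salts formed by simple O–H deprotonation (phenoxides, carboxylates) count as forms of the numbered parent compounds; every other species formed in the flask is numbered. Compounds 4 and 12 are taken as purchased in enantiopure form.

## Route

Step 1
Reactants: 1 3,5-dimethoxyphenol; 2 1-bromo-3-methylbut-2-ene (prenyl bromide)
Product: 3 3,5-dimethoxy-2-(3-methylbut-2-en-1-yl)phenol
Conditions: NaH, toluene, 0 °C; 2, rt
Reagents that add atoms: none
Why: C-alkylation of a sodium phenoxide ion pair in a non-polar solvent goes to the ortho carbon; the two ortho positions of 1 are equivalent, so one C-prenyl phenol results, with O-alkylation and para attack as the side reactions to be separated.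

Step 2
Reactants: 3; 4 (R)-4-methyloxetan-2-one ((R)-β-butyrolactone)
Product: 5 (S)-3-[3,5-dimethoxy-2-(3-methylbut-2-en-1-yl)phenoxy]butanoic acid
Conditions: NaH, DMF, 0 °C; 4, rt; aq. HCl
Reagents that add atoms: none
Why: Phenoxide opens the strained β-lactone by SN2 attack at C4 (alkyl–oxygen cleavage) with inversion, so the (R)-lactone should give the (S)-aryloxy acid; this sets C2 of ring B.

Step 3
Reactants: 5
Product: 7 (S)-5,7-dimethoxy-2-methyl-8-(3-methylbut-2-en-1-yl)chroman-4-one, via mixed trifluoroacetic anhydride 6 (not isolated)
Conditions: (CF3CO)2O, CH2Cl2, 0 °C → rt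
Reagents that add atoms: none
Why: Intramolecular Friedel–Crafts acylation through the mixed anhydride closes ring B (six-membered) at the only free position ortho to O1, a carbon activated by all three oxygens; C2 is not involved, and the short, cold reaction is meant to spare the prenyl group.

Step 4
Reactants: 7
Product: 9 (2S,3S)-5,7-dimethoxy-2,3-dimethyl-8-(3-methylbut-2-en-1-yl)chroman-4-one, via lithium enolate 8 (not isolated)
Conditions: LiN(SiMe3)2, THF, −78 °C; MeI, −78 → −40 °C
Reagents that add atoms: iodomethane, CI
Why: Kinetic enolate alkylation; methyl iodide should add anti to the pseudo-equatorial C2 methyl group to give the trans (2S,3S) isomer, which is also the more stable one. At low temperature the enolate should not expel the aryloxide, because the C2–O1 bond lies close to the enolate plane.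

Step 5
Reactants: 9
Product: 11 (2S,3S)-5-hydroxy-7-methoxy-2,3-dimethyl-8-(3-methylbut-2-en-1-yl)chroman-4-one, via dichloroboryl ether 10 (not isolated)
Conditions: BCl3, CH2Cl2, −78 → 0 °C; H2O
Reagents that add atoms: none
Why: Chelation-controlled ether cleavage: BCl3 binds C4=O and the peri 5-OMe in a six-membered chelate, so only that methyl group is lost; the 7-OMe of the target stays.

Step 6
Reactants: 12 (S)-but-3-en-2-ol; 13 methyl but-3-enoate
Product: 14 methyl (S,E)-5-hydroxyhex-3-enoate
Conditions: RuCl2(=CHPh)(PCy3)(H2IMes) (second-generation Grubbs catalyst, 2 mol %), 13 in excess, CH2Cl2, 40 °C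
Reagents that add atoms: none
Why: Olefin cross-metathesis of a secondary allylic alcohol with a terminal alkene is E-selective and does not touch the carbinol centre; the E isomer is purified, because the alkene geometry later decides the configuration of C3′.

Step 7
Reactants: 11; 14
Product: 15 methyl (R,E)-5-{[(2S,3S)-7-methoxy-2,3-dimethyl-8-(3-methylbut-2-en-1-yl)-4-oxochroman-5-yl]oxy}hex-3-enoate
Conditions: PPh3, diisopropyl azodicarboxylate, toluene, 0 °C → rt
Reagents that add atoms: none
Why: Mitsunobu etherification: the chelated 5-OH is acidic enough to act as pronucleophile and should displace the activated secondary allylic alcohol by SN2 with inversion (S to R at C5′); the neutral conditions leave C2, C3 and the β,γ-unsaturated ester alone.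

Step 8
Reactants: 15
Product: 17 methyl (S,E)-3-[(2S,3S)-5-hydroxy-7-methoxy-2,3-dimethyl-8-(3-methylbut-2-en-1-yl)-4-oxochroman-6-yl]hex-4-enoate, via ring-A dienone 16 (not isolated)
Conditions: Eu(fod)3 (10 mol %; fod = 6,6,7,7,8,8,8-heptafluoro-2,2-dimethyloctane-3,5-dionate), toluene, 80 °C
Reagents that add atoms: none
Why: Aromatic Claisen rearrangement with 1,3-chirality transfer: Eu(fod)3 chelates C4=O and O5, weakens the O5–C5′ bond, and the allyl unit migrates suprafacially through a six-membered chair transition state with the C5′ methyl group pseudo-equatorial, forming C6–C3′ on the allyl face that O5 leaves. The closest known reaction types are the thermal or lanthanide-catalysed ortho-Claisen rearrangement of enantioenriched (E)-1-methylallyl aryl ethers and that of 5-O-allyl ethers of 4-oxochromans. No ring is closed; the ring-A dienone 16 regains aromaticity by enolisation to the chelated 5-OH phenol. The only new stereocentre, C3′, is controlled by the C5′ configuration together with the E geometry of C3′=C4′: (5′R,E) should give (3′S) with an (E)-propenyl group, the arrangement that becomes 3′R on saturation. Regioselectivity requires migration to C6 only, and the substrate secures it: C6 is the single unsubstituted carbon of ring A, while the other ortho carbon C4a and the para carbon C8 are quaternary, so a dienone formed there cannot tautomerise and reverts. Stereochemical fidelity requires the concerted path to outrun ionisation of the ether, which the mild Lewis acid and moderate temperature favour; the minor (Z)-propenyl isomer, of opposite configuration at C3′, is removed by chromatography before step 9. C2, C3 and the prenyl group are spectators under these neutral conditions.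

Step 9
Reactants: 17
Product: 18 methyl (R)-3-[(2S,3S)-5-hydroxy-7-methoxy-2,3-dimethyl-8-(3-methylbut-2-en-1-yl)-4-oxochroman-6-yl]hexanoate
Conditions: H2 (3 atm), RhCl(PPh3)3 (5 mol %), toluene/EtOH, rt
Reagents that add atoms: none
Why: Homogeneous hydrogenation with RhCl(PPh3)3 is very sensitive to alkene substitution, so the 1,2-disubstituted propenyl group should be reduced while the trisubstituted prenyl group, the ketone and the ester stay; this catalyst also causes little double-bond migration, which protects C3′. The descriptor changes from S to R only through the priority rules.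

Step 10
Reactants: 18
Product: 20 (R)-3-[(2S,3S)-5-hydroxy-7-methoxy-2,3-dimethyl-8-(3-methylbut-2-en-1-yl)-4-oxochroman-6-yl]hexanoic acid (CNP0233409.1), via trimethylstannyl ester 19 (not isolated)
Conditions: Me3SnOH, ClCH2CH2Cl, 70 °C; cold 0.5 M aq. HCl
Reagents that add atoms: trimethyltin hydroxide, C[Sn](C)(C)O
Why: Me3SnOH cleaves methyl esters under nearly neutral conditions, which avoids enolisation at C3 and retro-oxa-Michael opening at C2; brief cold acidification frees the acid without lactonisation onto the chelated 5-OH.

## Compound list

1 | 3,5-dimethoxyphenol | COc1cc(O)cc(OC)c1 | starting material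
2 | 1-bromo-3-methylbut-2-ene (prenyl bromide) | CC(C)=CCBr | starting material
3 | 3,5-dimethoxy-2-(3-methylbut-2-en-1-yl)phenol | COc1cc(O)c(CC=C(C)C)c(OC)c1 | intermediate
4 | (R)-4-methyloxetan-2-one | C[C@@H]1CC(=O)O1 | starting material
5 | (S)-3-[3,5-dimethoxy-2-(3-methylbut-2-en-1-yl)phenoxy]butanoic acid | COc1cc(OC)c(CC=C(C)C)c(O[C@@H](C)CC(=O)O)c1 | intermediate
6 | (S)-3-[3,5-dimethoxy-2-(3-methylbut-2-en-1-yl)phenoxy]butanoic trifluoroacetic anhydride | COc1cc(OC)c(CC=C(C)C)c(O[C@@H](C)CC(=O)OC(=O)C(F)(F)F)c1 | intermediate
7 | (S)-5,7-dimethoxy-2-methyl-8-(3-methylbut-2-en-1-yl)chroman-4-one | COc1cc(OC)c2c(c1CC=C(C)C)O[C@@H](C)CC2=O | intermediate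
8 | lithium (S)-5,7-dimethoxy-2-methyl-8-(3-methylbut-2-en-1-yl)-2H-chromen-4-olate | COc1cc(OC)c2c(c1CC=C(C)C)O[C@@H](C)C=C2O[Li] | intermediate
9 | (2S,3S)-5,7-dimethoxy-2,3-dimethyl-8-(3-methylbut-2-en-1-yl)chroman-4-one | COc1cc(OC)c2c(c1CC=C(C)C)O[C@@H](C)[C@H](C)C2=O | intermediate
10 | (2S,3S)-5-(dichloroboryloxy)-7-methoxy-2,3-dimethyl-8-(3-methylbut-2-en-1-yl)chroman-4-one | COc1cc(OB(Cl)Cl)c2c(c1CC=C(C)C)O[C@@H](C)[C@H](C)C2=O | intermediate
11 | (2S,3S)-5-hydroxy-7-methoxy-2,3-dimethyl-8-(3-methylbut-2-en-1-yl)chroman-4-one | COc1cc(O)c2c(c1CC=C(C)C)O[C@@H](C)[C@H](C)C2=O | intermediate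
12 | (S)-but-3-en-2-ol | C[C@H](O)C=C | starting material
13 | methyl but-3-enoate | C=CCC(=O)OC | starting material
14 | methyl (S,E)-5-hydroxyhex-3-enoate | C[C@H](O)/C=C/CC(=O)OC | intermediate
15 | methyl (R,E)-5-{[(2S,3S)-7-methoxy-2,3-dimethyl-8-(3-methylbut-2-en-1-yl)-4-oxochroman-5-yl]oxy}hex-3-enoate | COc1cc(O[C@H](C)/C=C/CC(=O)OC)c2c(c1CC=C(C)C)O[C@@H](C)[C@H](C)C2=O | intermediate
16 | methyl (S,E)-3-[(2S,3S)-7-methoxy-2,3-dimethyl-8-(3-methylbut-2-en-1-yl)-4,5-dioxo-3,4,5,6-tetrahydro-2H-chromen-6-yl]hex-4-enoate (ring-A 2,4-dienone, C6 not defined) | C/C=C/[C@H](CC(=O)OC)C1C(=O)C2=C(O[C@@H](C)[C@H](C)C2=O)C(CC=C(C)C)=C1OC | intermediate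
17 | methyl (S,E)-3-[(2S,3S)-5-hydroxy-7-methoxy-2,3-dimethyl-8-(3-methylbut-2-en-1-yl)-4-oxochroman-6-yl]hex-4-enoate | C/C=C/[C@H](CC(=O)OC)c1c(O)c2c(c(CC=C(C)C)c1OC)O[C@@H](C)[C@H](C)C2=O | intermediate
18 | methyl (R)-3-[(2S,3S)-5-hydroxy-7-methoxy-2,3-dimethyl-8-(3-methylbut-2-en-1-yl)-4-oxochroman-6-yl]hexanoate | CCC[C@H](CC(=O)OC)c1c(O)c2c(c(CC=C(C)C)c1OC)O[C@@H](C)[C@H](C)C2=O | intermediate
19 | trimethylstannyl (R)-3-[(2S,3S)-5-hydroxy-7-methoxy-2,3-dimethyl-8-(3-methylbut-2-en-1-yl)-4-oxochroman-6-yl]hexanoate | CCC[C@H](CC(=O)O[Sn](C)(C)C)c1c(O)c2c(c(CC=C(C)C)c1OC)O[C@@H](C)[C@H](C)C2=O | intermediate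
20 | (R)-3-[(2S,3S)-5-hydroxy-7-methoxy-2,3-dimethyl-8-(3-methylbut-2-en-1-yl)-4-oxochroman-6-yl]hexanoic acid (CNP0233409.1) | CCC[C@H](CC(=O)O)c1c(O)c2c(c(CC=C(C)C)c1OC)O[C@@H](C)[C@H](C)C2=O | target

## Step count and least certain steps

Total: 10 steps. Longest linear sequence: 9 steps (1–5, 7–10); step 6 is a one-step side branch.

**Step 8 (key step).**
- What may go wrong: loss of stereochemical fidelity. Partial heterolysis of the chelated secondary allylic ether gives ion-pair recombination or a 1,3-shift, and the axial-methyl transition states lead to the (Z)-propenyl isomer of opposite configuration at C3′.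
- Fallback (from 11, back at 20): C3′ is set by catalyst control instead of chirality transfer. Phenol 11 is esterified with hex-2-ynoic acid (DCC, DMAP) to (2S,3S)-7-methoxy-2,3-dimethyl-8-(3-methylbut-2-en-1-yl)-4-oxochroman-5-yl hex-2-ynoate F1. Gold-catalysed intramolecular hydroarylation (Ph3PAuCl/AgOTf, ClCH2CH2Cl, rt) forms C6–C3′ at the only free ring-A position and gives the tricyclic 4-propylcoumarin F2. Copper hydride conjugate reduction (Cu(OAc)2, DTBM-SEGPHOS, (EtO)2MeSiH, t-BuOH) follows, with the ligand antipode chosen for the 4R product; it is expected to spare the hindered ketone and gives the dihydrocoumarin F3. Its aryl lactone is opened with Me3SnOH as in step 10 to give 20.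

**Step 2.**
- What may go wrong: the hindered ortho-prenyl phenoxide attacks the lactone acyl carbon instead of C4, or acts as a base and eliminates the lactone to crotonate, so the ether is not formed stereospecifically.
- Fallback (from 3, back at 5): Mitsunobu etherification of 3 with methyl (R)-3-hydroxybutanoate (PPh3, diisopropyl azodicarboxylate; inversion) gives methyl (S)-3-[3,5-dimethoxy-2-(3-methylbut-2-en-1-yl)phenoxy]butanoate F4, which is saponified (LiOH, aq. THF, 0 °C) to 5.

**Step 3.**
- What may go wrong: the liberated trifluoroacetic acid protonates the prenyl double bond (addition, or demethylative cyclisation onto the neighbouring methoxy group) in competition with ring closure.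
- Fallback (from 1, back at 7): an acid-tolerant allyl group is carried as a prenyl surrogate. Phenol 1 is ortho-C-allylated (NaH, toluene, allyl bromide) to 2-allyl-3,5-dimethoxyphenol F5 and opened onto 4 as in step 2 to (S)-3-(2-allyl-3,5-dimethoxyphenoxy)butanoic acid F6. Trifluoroacetic anhydride takes this through its mixed anhydride F7 to (S)-8-allyl-5,7-dimethoxy-2-methylchroman-4-one F8. Cross-metathesis with 2-methylbut-2-ene (second-generation Grubbs catalyst) converts the allyl into the prenyl group of 7.

**Step 7.**
- What may go wrong: SN2′ attack of the phenol, 1,4-elimination of the activated alcohol to the conjugated dienoate, or incomplete inversion.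
- Fallback (from 11, back at 15): the simpler alcohol 12 is coupled first. Mitsunobu reaction of 11 with 12 gives the 5-O-[(R)-but-3-en-2-yl] ether F9, and cross-metathesis of its terminal alkene with 13 (second-generation Grubbs catalyst, 40 °C, below the temperature of rearrangement) extends the chain to 15.

**Step 9.**
- What may go wrong: over-reduction of the prenyl group, or migration of the propenyl double bond toward C3′ before hydrogen is added, which would erase the new stereocentre.
- Fallback (from 17, back at 18): the prenyl alkene is masked by using the opposite selectivity of electrophilic epoxidation. mCPBA (1 equiv, NaHCO3, CH2Cl2, −20 °C) converts the trisubstituted alkene of 17 into the epoxide F10. The propenyl group is then hydrogenated (H2, RhCl(PPh3)3) to the saturated epoxide F11. Deoxygenation (MeReO3 cat., PPh3, benzene, rt) restores the prenyl group and gives 18.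

## Further compounds

F1 | step 8 | (2S,3S)-7-methoxy-2,3-dimethyl-8-(3-methylbut-2-en-1-yl)-4-oxochroman-5-yl hex-2-ynoate | COc1cc(OC(=O)C#CCCC)c2c(c1CC=C(C)C)O[C@@H](C)[C@H](C)C2=O
F2 | step 8 | (8S,9S)-5-methoxy-8,9-dimethyl-6-(3-methylbut-2-en-1-yl)-4-propyl-8,9-dihydro-2H,10H-pyrano[2,3-f]chromene-2,10-dione | CCCC1=CC(=O)Oc2c1c(OC)c(CC=C(C)C)c1O[C@@H](C)[C@H](C)C(=O)c12
F3 | step 8 | (4R,8S,9S)-5-methoxy-8,9-dimethyl-6-(3-methylbut-2-en-1-yl)-4-propyl-3,4,8,9-tetrahydro-2H,10H-pyrano[2,3-f]chromene-2,10-dione | CCC[C@@H]1CC(=O)Oc2c1c(OC)c(CC=C(C)C)c1O[C@@H](C)[C@H](C)C(=O)c12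
F4 | step 2 | methyl (S)-3-[3,5-dimethoxy-2-(3-methylbut-2-en-1-yl)phenoxy]butanoate | COc1cc(OC)c(CC=C(C)C)c(O[C@@H](C)CC(=O)OC)c1
F5 | step 3 | 2-allyl-3,5-dimethoxyphenol | COc1cc(O)c(CC=C)c(OC)c1
F6 | step 3 | (S)-3-(2-allyl-3,5-dimethoxyphenoxy)butanoic acid | COc1cc(OC)c(CC=C)c(O[C@@H](C)CC(=O)O)c1
F7 | step 3 | (S)-3-(2-allyl-3,5-dimethoxyphenoxy)butanoic trifluoroacetic anhydride | COc1cc(OC)c(CC=C)c(O[C@@H](C)CC(=O)OC(=O)C(F)(F)F)c1
F8 | step 3 | (S)-8-allyl-5,7-dimethoxy-2-methylchroman-4-one | COc1cc(OC)c2c(c1CC=C)O[C@@H](C)CC2=O
F9 | step 7 | (2S,3S)-5-{[(R)-but-3-en-2-yl]oxy}-7-methoxy-2,3-dimethyl-8-(3-methylbut-2-en-1-yl)chroman-4-one | COc1cc(O[C@H](C)C=C)c2c(c1CC=C(C)C)O[C@@H](C)[C@H](C)C2=O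
F10 | step 9 | methyl (S,E)-3-{(2S,3S)-8-[(3,3-dimethyloxiran-2-yl)methyl]-5-hydroxy-7-methoxy-2,3-dimethyl-4-oxochroman-6-yl}hex-4-enoate (epoxide carbon not defined) | C/C=C/[C@H](CC(=O)OC)c1c(O)c2c(c(CC3OC3(C)C)c1OC)O[C@@H](C)[C@H](C)C2=O
F11 | step 9 | methyl (R)-3-{(2S,3S)-8-[(3,3-dimethyloxiran-2-yl)methyl]-5-hydroxy-7-methoxy-2,3-dimethyl-4-oxochroman-6-yl}hexanoate (epoxide carbon not defined) | CCC[C@H](CC(=O)OC)c1c(O)c2c(c(CC3OC3(C)C)c1OC)O[C@@H](C)[C@H](C)C2=O
A1 | alternative 1 | 5,7-dihydroxy-4-propyl-2H-chromen-2-one | CCCc1cc(=O)oc2cc(O)cc(O)c12
A2 | alternative 1 | 5,7-dihydroxy-8-[(E)-2-methylbut-2-enoyl]-4-propyl-2H-chromen-2-one | CCCc1cc(=O)oc2c(C(=O)/C(C)=C/C)c(O)cc(O)c12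
A3 | alternative 2 | 5-methoxy-8,9-dimethyl-6-(3-methylbut-2-en-1-yl)-4-propyl-2H,10H-pyrano[2,3-f]chromene-2,10-dione | CCCc1cc(=O)oc2c1c(OC)c(CC=C(C)C)c1oc(C)c(C)c(=O)c12
A4 | alternative 3 | (S)-4-propyloxetan-2-one | CCC[C@H]1CC(=O)O1
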